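**Plan**
- Retrosynthesis: the furanone O–C2 bond is cut and the O1–C7a bond re-formed, which re-expands ring C to the 4-pyranone of the epoxide 9. The ester carbon is then put back into ring A (benzilic ester rearrangement run backwards) to give the flavone-5,6-quinone 6. The flavone is cut at O1–C2 and C2–C3 to acetophenone 1 and acid chloride 2.
- Forward: C-acylation and cyclodehydration build ring C as a pyranone on ring A (flavone 4); AlBr3 frees the 5,6-catechol and the phenol; Ag2O gives the o-quinone; ring A contracts from six to five carbons (step 5); the C4a=C7a bond is epoxidised (step 7); ring C contracts from pyranone to furanone (step 8).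
- Enabling feature: in 9, C7a carries both the pyranone oxygen O1 and the oxirane oxygen (an acetal carbon), and O1 is the ring oxygen of a vinylogous ester (O1–C2=C3–C4=O). Opening the oxirane at C7a therefore unzips the pyranone and leaves a hydroxyl on C4a, α′ to the C4/C2 1,3-diketone. That hydroxyl recloses on C2 as the 3(2H)-furanone, and C7a stays in ring A as its ketone.
- Stereochemistry: C5 comes from the catalyst-controlled benzilic ester rearrangement (step 5). The spiro carbon C4a comes from the C5-hydroxyl-directed epoxidation (step 7) and is carried with retention through step 8. The spiro β-hydroxy ketone, which can undergo retro-aldol cleavage, is never exposed to base.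

Key step: step 8

Remark: 1 and 2 are taken as catalogue compounds.
Remark: atom numbers are those of chromen-4-one for 4–6 and those of cyclopenta[b]pyran (O1, C2, C3, C4, C4a, C5, C6, C7, C7a) for 7–9; the latter are kept in the text for 10–12 so that each atom can be followed.

**Route**

Step 1
Reactants: 1 1-(2-hydroxy-3,4,5,6-tetramethoxyphenyl)ethan-1-one; 2 4-(benzyloxy)benzoyl chloride
Product: 3 1-[4-(benzyloxy)phenyl]-3-(2-hydroxy-3,4,5,6-tetramethoxyphenyl)propane-1,3-dione
Conditions: LiN(SiMe3)2 (3.2 equiv), THF, −78 °C; then 2, −78 → −10 °C; aq. HCl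
Reagents that add atoms: none
Why: Baker–Venkataraman-type C-acylation, in which the lithium phenoxide/enolate dianion of 1 is acylated at carbon by 2 and the excess amide holds the 1,3-diketone as its enolate; no stereocentre is formed.

Step 2
Reactants: 3 the 1,3-diketone
Product: 4 2-[4-(benzyloxy)phenyl]-5,6,7,8-tetramethoxy-4H-chromen-4-one
Conditions: TsOH·H2O (cat.), toluene, reflux (Dean–Stark)
Reagents that add atoms: none
Why: Acid-catalysed cyclodehydration of the o-hydroxyaryl 1,3-diketone (hemiketal formation by the phenol, then loss of water) should give the flavone; no stereocentre is formed.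

Step 3
Reactants: 4 the tetramethoxyflavone
Product: 5 5,6-dihydroxy-2-(4-hydroxyphenyl)-7,8-dimethoxy-4H-chromen-4-one (thymusin)
Conditions: AlBr3 (6 equiv), MeCN, 0 °C → rt; then 1 M HCl, 50 °C
Reagents that add atoms: none
Why: Chelation-controlled ether cleavage, in which aluminium bound to the C4 carbonyl cleaves the peri 5-OMe and the resulting 5-O–Al cleaves the neighbouring 6-OMe through a five-membered catecholate, while 7-OMe and 8-OMe lack this assistance and the benzyl ether falls to the same Lewis acid.

Step 4
Reactants: 5 thymusin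
Product: 6 2-(4-hydroxyphenyl)-7,8-dimethoxy-4H-chromene-4,5,6-trione (the flavone-5,6-quinone)
Conditions: Ag2O (3 equiv), Na2SO4, THF, rt, dark; filtration through Celite
Reagents that add atoms: none
Why: Two-electron oxidation of the catechol to the o-quinone under neutral, dry conditions; the 4-hydroxyphenyl group is a monophenol conjugated to the pyranone carbonyl and should not be oxidised.

Step 5
Reactants: 6 the flavone-5,6-quinone
Product: 7 methyl (5S)-5-hydroxy-2-(4-hydroxyphenyl)-6,7-dimethoxy-4-oxo-4,5-dihydrocyclopenta[b]pyran-5-carboxylate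
Conditions: Cu(OTf)2 (10 mol %), 2,2′-(propane-2,2-diyl)bis(4-tert-butyl-4,5-dihydrooxazole) (11 mol %, one enantiomer), MeOH (5 equiv), 4 Å MS, CH2Cl2, −20 °C → rt
Reagents that add atoms: methanol, CO
Why: Proposed new method: the 5,6-dione should bind the divalent copper–bis(oxazoline) complex as a five-membered O5/O6 chelate, methanol adds to one of the two activated carbonyls, and in the copper-bound hemiketal the ring bond next to the hemiketal carbon shifts to the neighbouring carbonyl carbon (1,2-shift, ring A six → five) while the hemiketal carbon leaves the ring plane as the ester carbon, on the face left open by the tert-butyl groups, which fixes C5 (the ligand antipode that gives (5S)-7 is kept); either carbonyl gives the same constitution, and the closest known reaction types are the alkoxide-mediated benzilic ester rearrangement of 1,2-diones and o-quinones and the Cu(OTf)2/bis(oxazoline)-catalysed enantioselective additions to chelating 1,2-dicarbonyl compounds.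

Step 6
Reactants: 7 the (5S)-hydroxy ester
Product: 8 methyl (5S)-5-hydroxy-6,7-dimethoxy-2-[4-(methoxymethoxy)phenyl]-4-oxo-4,5-dihydrocyclopenta[b]pyran-5-carboxylate
Conditions: MOMCl, i-Pr2NEt, CH2Cl2, 0 °C → rt
Reagents that add atoms: chloromethyl methyl ether, COCCl
Why: Williamson-type alkylation of the phenol only, since the tertiary, ester-bearing C5 hydroxyl is hindered and poorly nucleophilic; the phenol is masked because a phenoxide would, through C2=C3–C4=O, deactivate the enone needed in step 7.

Step 7
Reactants: 8 the MOM ether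
Product: 9 methyl (4aS,5R,7aS)-4a,7a-epoxy-5-hydroxy-6,7-dimethoxy-2-[4-(methoxymethoxy)phenyl]-4-oxo-4,4a,5,7a-tetrahydrocyclopenta[b]pyran-5-carboxylate (oxirane oxygen cis to the C5 hydroxyl; used crude)
Conditions: t-BuOOH (in decane, 2 equiv), DBU (1.2 equiv), CH2Cl2, −20 → 0 °C; cold pH 7 buffer work-up
Reagents that add atoms: tert-butyl hydroperoxide, CC(C)(C)OO
Why: Weitz–Scheffer epoxidation in which the peroxide adds to C7a, the β-carbon of the C4 enone (the δ-carbon C6 is shielded by the quaternary C5 and C2 by its aryl group), and the enolate closes on oxygen at C4a; hydrogen bonding to the C5 hydroxyl and the bulk of the ester on the other face should place the oxirane cis to the hydroxyl, which sets C4a and C7a.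

Step 8
Reactants: 9 the epoxide
Product: 12 methyl (5S,6R)-6-hydroxy-2-(4-hydroxyphenyl)-7,8-dimethoxy-4,9-dioxo-1-oxaspiro[4.4]nona-2,7-diene-6-carboxylate, via hydroxy triketone 10 (not isolated), via MOM ether 11 (not isolated)
Conditions: PPTS (cat.), MeCN/H2O 4:1, 0 °C → rt; then CF3CO2H, rt
Reagents that add atoms: water, O
Why: Mild acid opens the oxirane of 9 at the acetal carbon C7a (ionisation is helped by the lone pair of O1, by the C6=C7 enol ether and, from the rear, by the C5 ester carbonyl, which lies anti to the oxirane oxygen because the oxirane is cis to the C5 hydroxyl); water adds at C7a and the hemiketal collapses to the C7a ketone with loss of O1 as the enol of the aroylacetyl chain, which opens the pyranone and gives 10 with a tertiary hydroxyl on C4a. This hydroxyl, α′ to the 1,3-diketone, adds to the aryl ketone carbon C2 (5-exo-trig hemiketal formation) and loss of water gives the 3(2H)-furanone 11, so the six-membered ring O1–C2–C3–C4–C4a–C7a has become the five-membered ring O–C2–C3–C4–C4a with C7a left in ring A as its ketone; CF3CO2H then cleaves the MOM ether. The closest known reaction types are the acid hydrolysis of epoxy ethers to α-hydroxy ketones, the acid-catalysed cyclodehydration of α′-hydroxy-1,3-diketones to 3(2H)-furanones and the oxidative contraction of ring C of flavonols to benzofuran-3(2H)-ones. No stereocentre is created: the spiro carbon C4a keeps the C–O bond made in step 7 (retention), so the furanone oxygen stays cis to the C5 hydroxyl, and C5 is untouched. The step needs water to be captured at C7a and not at C6 (which would cost the C6 methoxyl) and no 1,2-shift of the C4 acyl group to C7a (which would put the spiro centre on the wrong carbon); the rear-side participation of the ester, the neighbouring C4a oxygen and the large excess of water should secure this. It also needs closure through the C4a hydroxyl and not the C5 hydroxyl (6-exo, to a dihydropyranone); the five-membered closure is the faster one and the C5 hydroxyl is deactivated by its geminal ester.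

**Compound list**

1 | 1-(2-hydroxy-3,4,5,6-tetramethoxyphenyl)ethan-1-one | CC(=O)c1c(O)c(OC)c(OC)c(OC)c1OC | starting material
2 | 4-(benzyloxy)benzoyl chloride | O=C(Cl)c1ccc(OCc2ccccc2)cc1 | starting material
3 | 1-[4-(benzyloxy)phenyl]-3-(2-hydroxy-3,4,5,6-tetramethoxyphenyl)propane-1,3-dione | O=C(CC(=O)c1c(O)c(OC)c(OC)c(OC)c1OC)c1ccc(OCc2ccccc2)cc1 | intermediate
4 | 2-[4-(benzyloxy)phenyl]-5,6,7,8-tetramethoxy-4H-chromen-4-one | COc1c(OC)c(OC)c2oc(-c3ccc(OCc4ccccc4)cc3)cc(=O)c2c1OC | intermediate
5 | 5,6-dihydroxy-2-(4-hydroxyphenyl)-7,8-dimethoxy-4H-chromen-4-one (thymusin) | COc1c(O)c(O)c2c(=O)cc(-c3ccc(O)cc3)oc2c1OC | intermediate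
6 | 2-(4-hydroxyphenyl)-7,8-dimethoxy-4H-chromene-4,5,6-trione | O=C1C(=O)C(OC)=C(OC)C2=C1C(=O)C=C(c1ccc(O)cc1)O2 | intermediate
7 | methyl (5S)-5-hydroxy-2-(4-hydroxyphenyl)-6,7-dimethoxy-4-oxo-4,5-dihydrocyclopenta[b]pyran-5-carboxylate | COC(=O)[C@@]1(O)C(OC)=C(OC)C2=C1C(=O)C=C(c1ccc(O)cc1)O2 | intermediate
8 | methyl (5S)-5-hydroxy-6,7-dimethoxy-2-[4-(methoxymethoxy)phenyl]-4-oxo-4,5-dihydrocyclopenta[b]pyran-5-carboxylate | COC(=O)[C@@]1(O)C(OC)=C(OC)C2=C1C(=O)C=C(c1ccc(OCOC)cc1)O2 | intermediate
9 | methyl (4aS,5R,7aS)-4a,7a-epoxy-5-hydroxy-6,7-dimethoxy-2-[4-(methoxymethoxy)phenyl]-4-oxo-4,4a,5,7a-tetrahydrocyclopenta[b]pyran-5-carboxylate | COC(=O)[C@@]1(O)C(OC)=C(OC)[C@]23O[C@]12C(=O)C=C(c1ccc(OCOC)cc1)O3 | intermediate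
10 | methyl (1S,5S)-1,5-dihydroxy-2,3-dimethoxy-5-{3-[4-(methoxymethoxy)phenyl]-3-oxopropanoyl}-4-oxocyclopent-2-ene-1-carboxylate (cis-diol) | COC(=O)[C@@]1(O)C(OC)=C(OC)C(=O)[C@@]1(O)C(=O)CC(=O)c1ccc(OCOC)cc1 | intermediate
11 | methyl (5S,6R)-6-hydroxy-7,8-dimethoxy-2-[4-(methoxymethoxy)phenyl]-4,9-dioxo-1-oxaspiro[4.4]nona-2,7-diene-6-carboxylate | COC(=O)[C@@]1(O)C(OC)=C(OC)C(=O)[C@]12OC(c1ccc(OCOC)cc1)=CC2=O | intermediate
12 | methyl (5S,6R)-6-hydroxy-2-(4-hydroxyphenyl)-7,8-dimethoxy-4,9-dioxo-1-oxaspiro[4.4]nona-2,7-diene-6-carboxylate | COC(=O)[C@@]1(O)C(OC)=C(OC)C(=O)[C@]12OC(c1ccc(O)cc1)=CC2=O | target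

**Step count and risks**

Total step count: 8. Longest linear sequence: 8 (the route is linear from 1).

Steps most likely to fail:

1. Step 5. The enantioinduction may be low, because the quinone can bind copper through O4/O5 as well as O5/O6 and methanol can add at C5 or C6. Methanol may also add in conjugate fashion at C8a and open ring C. The fallback uses known chemistry and replaces catalyst control by resolution. It sets out from 6: Ba(OH)2 in aqueous THF at 0 °C should effect the benzilic acid rearrangement to the racemic hydroxy acid F1. This is crystallised as its 1-phenylethylammonium salt F2 (with the enantiomer of the amine that brings down the wanted acid). Acidification frees the (5S)-acid F3, and Me3SiCHN2 in MeOH/toluene at 0 °C esterifies the carboxylic acid without touching the phenol. The fallback comes back to the route at 7.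

2. Step 8. Water may be captured at C6 instead of C7a with loss of the C6 methoxyl. The C4 acyl group may shift to C7a. The diketone may close through the C5 hydroxyl to a six-membered ring. The fallback steers the opening with a temporary lactone bridge. It sets out from 8: LiOH in THF/H2O gives the carboxylic acid F4. Epoxidation as in step 7 then places the oxirane anti to the carboxylate, which opens it from the rear at C7a and gives the bridged lactone F5. Catalytic NaOMe in MeOH at −20 °C, quenched cold with acid, cleaves the lactone at the acyl–oxygen bond and the freed C7a hemiketal collapses. The fallback comes back to the route at 10, which is closed and deprotected with CF3CO2H as in step 8.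

3. Step 7. The peroxide may add too slowly to the donor-substituted C7a, may attack C2 or C6, or may be delivered anti to the hydroxyl; the oxirane may also open prematurely under base. The fallback replaces nucleophilic epoxidation by a hydrogen-bond-directed syn-dihydroxylation. It sets out from 8: OsO4·TMEDA in CH2Cl2 at −78 °C, delivered by the C5 hydroxyl, followed by aqueous Na2SO3, should give the cis-diol hemiketal F6. This loses O1 from C7a spontaneously, and the fallback comes back to the route at 10.

**Further compounds**

F1 | step 5 | racemic 5-hydroxy-2-(4-hydroxyphenyl)-6,7-dimethoxy-4-oxo-4,5-dihydrocyclopenta[b]pyran-5-carboxylic acid | OC(=O)C1(O)C(OC)=C(OC)C2=C1C(=O)C=C(c1ccc(O)cc1)O2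
F2 | step 5 | 1-phenylethylammonium (5S)-5-hydroxy-2-(4-hydroxyphenyl)-6,7-dimethoxy-4-oxo-4,5-dihydrocyclopenta[b]pyran-5-carboxylate (the structure does not show the hand of the amine) | [O-]C(=O)[C@@]1(O)C(OC)=C(OC)C2=C1C(=O)C=C(c1ccc(O)cc1)O2.CC([NH3+])c1ccccc1
F3 | step 5 | (5S)-5-hydroxy-2-(4-hydroxyphenyl)-6,7-dimethoxy-4-oxo-4,5-dihydrocyclopenta[b]pyran-5-carboxylic acid | OC(=O)[C@@]1(O)C(OC)=C(OC)C2=C1C(=O)C=C(c1ccc(O)cc1)O2
F4 | step 8 | (5S)-5-hydroxy-6,7-dimethoxy-2-[4-(methoxymethoxy)phenyl]-4-oxo-4,5-dihydrocyclopenta[b]pyran-5-carboxylic acid | OC(=O)[C@@]1(O)C(OC)=C(OC)C2=C1C(=O)C=C(c1ccc(OCOC)cc1)O2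
F5 | step 8 | bridged γ-lactone between the C5 carboxyl and C7a, with hydroxyls on C4a and C5 (2-oxabicyclo[2.2.1]hept-5-en-3-one core fused to the dihydropyranone) | O=C1O[C@@]23OC(c4ccc(OCOC)cc4)=CC(=O)[C@@]2(O)[C@]1(O)C(OC)=C3OC
F6 | step 7 | methyl 4a,5,7a-trihydroxy-6,7-dimethoxy-2-[4-(methoxymethoxy)phenyl]-4-oxo-4,4a,5,7a-tetrahydrocyclopenta[b]pyran-5-carboxylate (all three hydroxyls cis) | COC(=O)[C@@]1(O)C(OC)=C(OC)[C@@]2(O)OC(c3ccc(OCOC)cc3)=CC(=O)[C@@]12O
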